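The lactone is treated as a ring-expanded ketone: without O1, the 31-membered ring shrinks to the 30-membered carbocycle cyclotriacontanone, whose two halves on either side of carbonyl carbon C2 are identical. That symmetry lets the bond mapping onto C2–C3 be forged by reductive coupling of the two equal ester carbonyls of dimethyl triacontanedioate, a linear C30 diester prepared by Kolbe dimerisation of a C16 half ester. The acyloin condensation with chlorotrimethylsilane trapping closes the all-carbon ring in a single operation. Desilylation and zinc reduction in one flask give the ketone, and a Baeyer–Villiger oxidation, free of regiochemical issues since both α-carbons are equivalent, inserts O1 last.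

Key step: step 4

Remark: the target is achiral and saturated, so no stereocontrol is needed; ring atoms are numbered O1, C2 (carbonyl carbon), C3 to C31.

Step 1
Reactants: 1 hexadecanedioic acid
Product: 2 dimethyl hexadecanedioate
Conditions: MeOH (solvent), H2SO4 (cat.), reflux
Reagents that add atoms: methanol, CO
Why: Fischer esterification in a large excess of methanol should drive both carboxyl groups of the unfunctionalised diacid to the diester.

Step 2
Reactants: 2 dimethyl hexadecanedioate
Product: 4 16-methoxy-16-oxohexadecanoic acid, via barium half-ester salt 3 (not isolated)
Conditions: Ba(OH)2 (0.5 equiv), dry MeOH, 35 °C; precipitate washed by decantation, then cold 2 M HCl, Et2O; recovered 2 and 1 returned to the sequence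
Reagents that add atoms: barium hydroxide, [Ba+2].[OH-].[OH-]
Why: Ester saponification limited to one hydroxide per diester should stop at the half ester, because its barium salt precipitates from methanol and is thereby withdrawn from a second hydrolysis (desymmetrising mono-saponification).

Step 3
Reactants: 4 16-methoxy-16-oxohexadecanoic acid (two molecules, homocoupling)
Product: 5 dimethyl triacontanedioate
Conditions: Pt anode, Pt cathode, undivided cell, MeOH, NaOMe (0.05 equiv), 50 °C, constant current at high anodic current density until faintly alkaline
Reagents that add atoms: none
Why: Kolbe electrolysis of the unbranched carboxylate should give, after anodic loss of CO2, primary 14-(methoxycarbonyl)tetradecyl radicals that dimerise at the platinum surface, the remote ester being inert, so that two C15 halves are joined at the midpoint of the C30 chain.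

Step 4
Reactants: 5 dimethyl triacontanedioate
Product: 8 1,2-bis(trimethylsilyloxy)cyclotriacont-1-ene, via cyclotriacontane-1,2-dione 6 (not isolated), via disodium cyclotriacont-1-ene-1,2-diolate 7 (not isolated)
Conditions: Na dispersion (4.4 equiv), Me3SiCl (4.6 equiv), toluene, reflux, Ar; 5 added as a warm dilute toluene solution over 24 h
Reagents that add atoms: chlorotrimethylsilane, C[Si](C)(C)Cl
Why: Electron transfer from the molten sodium surface to each ester carbonyl of 5 should generate two ketyl radical anions on the same chain, which combine through their carbonyl carbons; expulsion of two methoxides then gives dione 6, a further two-electron reduction gives enediolate 7, and chlorotrimethylsilane caps both oxygens to give 8. The closest known reaction type is the acyloin condensation of long-chain α,ω-diesters on sodium with silyl chloride trapping, the standard entry to large carbocycles. The 30-membered ring is closed by intramolecular ketyl–ketyl (radical–radical) coupling of the two chain termini adsorbed on the metal, forming the bond that maps onto C2–C3 of the target, and an unbranched polymethylene chain of this length closes without transannular strain. No stereocentre is formed, and the geometry of the enediol double bond is of no consequence because it is erased on desilylation. Selectivity for ring closure over chain growth and over alkoxide-induced ester condensation is required; it should be secured by feeding the diester slowly onto an excess of metal, by scavenging methoxide as its silyl ether, and by the absence of any other reducible or acidic group in 5.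

Step 5
Reactants: 8 1,2-bis(trimethylsilyloxy)cyclotriacont-1-ene
Product: 10 cyclotriacontanone, via 2-hydroxycyclotriacontanone 9 (not isolated)
Conditions: 2 M HCl, dioxane (degassed), 60 °C, Ar; then Zn dust, conc. HCl, AcOH, 75–80 °C, same flask
Reagents that add atoms: none
Why: Acid hydrolysis of the two silyl enol ether groups should release the racemic acyloin 9, and zinc–acid reductive deoxygenation of this α-ketol (electron transfer to the carbonyl, loss of the α-hydroxyl as water, tautomerisation of the enol) should leave the ketone, the reducing medium also shielding 9 from autoxidation.

Step 6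
Reactants: 10 cyclotriacontanone
Product: 11 oxacyclohentriacontan-2-one (30-triacontanolide)
Conditions: (CF3CO)2O, urea·H2O2, Na2HPO4, CH2Cl2, 0 °C to reflux
Reagents that add atoms: urea–hydrogen peroxide, NC(N)=O.OO (its oxygen is delivered as trifluoroperacetic acid, OOC(=O)C(F)(F)F)
Why: Baeyer–Villiger oxidation with the strongly electrophilic trifluoroperacetic acid should add to the unhindered carbonyl and make a primary ring carbon migrate to oxygen, and since the two α-carbons of 10 are equivalent either migration gives the same 31-membered lactone, the phosphate buffer keeping trifluoroacetic acid from opening it.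

Compound list
1 | hexadecanedioic acid | OC(=O)CCCCCCCCCCCCCCC(=O)O | starting material
2 | dimethyl hexadecanedioate | COC(=O)CCCCCCCCCCCCCCC(=O)OC | intermediate
3 | barium half-ester salt, barium bis(16-methoxy-16-oxohexadecanoate) | [Ba+2].COC(=O)CCCCCCCCCCCCCCC(=O)[O-].COC(=O)CCCCCCCCCCCCCCC(=O)[O-] | intermediate
4 | 16-methoxy-16-oxohexadecanoic acid (methyl hydrogen hexadecanedioate) | COC(=O)CCCCCCCCCCCCCCC(=O)O | intermediate
5 | dimethyl triacontanedioate | COC(=O)CCCCCCCCCCCCCCCCCCCCCCCCCCCCC(=O)OC | intermediate
6 | cyclotriacontane-1,2-dione | O=C1C(=O)CCCCCCCCCCCCCCCCCCCCCCCCCCCC1 | intermediate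
7 | disodium cyclotriacont-1-ene-1,2-diolate | [Na+].[Na+].[O-]C1=C([O-])CCCCCCCCCCCCCCCCCCCCCCCCCCCC1 | intermediate
8 | 1,2-bis(trimethylsilyloxy)cyclotriacont-1-ene (double-bond geometry not controlled) | C[Si](C)(C)OC1=C(O[Si](C)(C)C)CCCCCCCCCCCCCCCCCCCCCCCCCCCC1 | intermediate
9 | 2-hydroxycyclotriacontanone (racemic) | O=C1C(O)CCCCCCCCCCCCCCCCCCCCCCCCCCCC1 | intermediate
10 | cyclotriacontanone | O=C1CCCCCCCCCCCCCCCCCCCCCCCCCCCCC1 | intermediate
11 | oxacyclohentriacontan-2-one (30-triacontanolide) | O=C1CCCCCCCCCCCCCCCCCCCCCCCCCCCCCO1 | target

Total step count: 6
Longest linear sequence: 6 steps (1 to 11)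

Steps most likely to fail

Step 4. Chain growth by intermolecular ketyl coupling may outrun cyclisation, or the sparingly soluble diester may coat the sodium and stall electron transfer. The fallback sets out from 5 and returns at 10, closing the carbocycle by carbonyl olefination instead. Diester 5 would be reduced with LiAlH4 in refluxing THF to triacontane-1,30-diol F1, which would be oxidised with IBX in hot ethyl acetate to triacontanedial F2. Slow addition of F2 to low-valent titanium made from TiCl3(DME)1.5 and Zn–Cu couple in refluxing DME (McMurry coupling) should give cyclotriacontene F3, whose alkene geometry is immaterial. Hydroboration with BH3·THF and oxidation with alkaline H2O2 should give cyclotriacontanol F4, and Dess–Martin oxidation in CH2Cl2 should then deliver ketone 10.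

Step 6. Peracid addition to a strain-free macrocyclic dialkyl ketone is slow, so conversion may stall, and acidolysis may reopen the lactone as it forms. The fallback sets out from 8 and returns at 11, introducing the ring oxygen by cleavage and relactonisation. Compound 8 would be hydrolysed with dilute HCl in degassed THF and acyloin 9 isolated. Periodic acid (H5IO6) in aqueous THF should cleave the α-ketol C–C bond to 30-oxotriacontanoic acid F5, and NaBH4 in ethanol–THF with NaOH should reduce only the aldehyde to give 30-hydroxytriacontanoic acid F6. Activation with 2,4,6-trichlorobenzoyl chloride and Et3N in warm THF would give 30-hydroxytriacontanoic 2,4,6-trichlorobenzoic anhydride F7. Slow addition of F7 to DMAP in refluxing toluene at high dilution (Yamaguchi macrolactonisation) should close the 31-membered ring of 11.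

Step 5. Reduction may run past the ketone to the alcohol or hydrocarbon (Clemmensen-type over-reduction), or stop short and leave unreduced ketol. The fallback sets out from 8 and returns at 10. Compound 8 would be hydrolysed as above and 9 isolated, then acetylated with Ac2O, pyridine and DMAP to 2-oxocyclotriacontyl acetate F8. SmI2 in THF–MeOH at −78 to −40 °C should then cleave the α-acetoxy group by single-electron reduction and give 10 without touching the carbonyl.

Further compounds
F1 | step 4 | triacontane-1,30-diol | OCCCCCCCCCCCCCCCCCCCCCCCCCCCCCCO
F2 | step 4 | triacontanedial | O=CCCCCCCCCCCCCCCCCCCCCCCCCCCCCC=O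
F3 | step 4 | cyclotriacontene (mixture of alkene isomers) | C1=CCCCCCCCCCCCCCCCCCCCCCCCCCCCC1
F4 | step 4 | cyclotriacontanol | OC1CCCCCCCCCCCCCCCCCCCCCCCCCCCCC1
F5 | step 6 | 30-oxotriacontanoic acid | O=CCCCCCCCCCCCCCCCCCCCCCCCCCCCCC(=O)O
F6 | step 6 | 30-hydroxytriacontanoic acid | OCCCCCCCCCCCCCCCCCCCCCCCCCCCCCC(=O)O
F7 | step 6 | 30-hydroxytriacontanoic 2,4,6-trichlorobenzoic anhydride | OCCCCCCCCCCCCCCCCCCCCCCCCCCCCCC(=O)OC(=O)c1c(Cl)cc(Cl)cc1Cl
F8 | step 5 | 2-oxocyclotriacontyl acetate (racemic) | CC(=O)OC1C(=O)CCCCCCCCCCCCCCCCCCCCCCCCCCCC1
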